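Early on, G runs ahead in the green flask: at 3.00 min it reads 16.8% against 6.5% of D.

| flask | X | temperature | remark | time |
|---|---|---|---|---|
| green | 0.44 M | 90 °C | run made earlier |  |
| eta | 0.12 M | 105 °C |  | 12 min |
| alpha | 0.40 M | 90 °C |  | 20 min |

green run (percent of the X charged)

| time / min | G / % | D / % | J / % |
|---|---|---|---|
| 0.417 | 2.4 | 2.3 | 0.2 |
| 1.00 | 5.5 | 2.2 | 2.2 |
| 2.00 | 12.0 | 4.0 | 0.6 |
| 3.00 | 16.8 | 6.5 | 0 |
| 4.00 | 17.7 | 8.4 | 1.1 |
| 6.00 | 18.9 | 13.8 | 0 |
| 8.00 | 23.6 | 14.7 | 1.6 |

(readings scatter by 1 percentage point)

* which one finishes higher in share of G in all that became G or D or J ("neither" within 2 percentage points) (eta / alpha / neither)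
* share of G in all that became G or D or J, eta
* share of G in all that became G or D or J, alpha

- the earlier runs do not show what temperature does; that part of a forecast is a guess

Does G keep that pace? No. From 3.00 min to 8.00 min, G gains 6.8 percentage points and D gains 8.2 points.

So what should we watch? Not the G share, which in the green readings falls from 72.1% at 3.00 min to 59.1% at 8.00 min. Take cX by difference and set cG against it. The hold is cG over cX, and the last green reading gives 0.393. If G sits in pre-equilibrium with X, the hold stands still while both fall.

Does it stand still? Not clearly. At 6.00 min it reads 0.281. Each reading scatters by 1 point, so the hold is a reading too. I choose the latest as my working value.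

And the loss? I count D and J as lost from the pool of X plus G. In the green flask that pool reads 83.7% at 8.00 min. Taken as first order, that is a decay time of 45.0 min, which I carry to alpha at the same temperature.

Alpha, then? After 20 min my alpha pool is 64.1%, so my X is 46.0%. The G share is the hold times cX, over what has reacted: 33.5%.

And eta? The runs do not show what temperature does, so I give no figure.

The forecast names alpha, with eta at 35% and alpha at 47%. Its ground: “G levels off while D keeps climbing, which suggests G slowly turns into D”. My alpha share lies below its figure.

The flasks give alpha as the higher, with eta at 28.7% and alpha at 38.6%.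

    X ⇌ G (K = 0.380, k = 0.0810 min⁻¹, Ea = 117 kJ mol⁻¹, ΔH = 38.0 kJ mol⁻¹)
    X ⇌ D (K = 2.00, k = 0.0280 min⁻¹, Ea = 114 kJ mol⁻¹, ΔH = 19.0 kJ mol⁻¹)
    X ⇌ J (K = 36.0, k = 0.00120 min⁻¹, Ea = 116 kJ mol⁻¹, ΔH = 3.00 kJ mol⁻¹)
    (constants at 90 °C)

Alpha at 20 min holds X at 49%, above my 46.0%, and its hold is 0.408. Eta at 12 min shows a hold of 0.666. Its neighbour is the same flask read at 20 min, where X stands at 25%. Carry eta's hold over. G is the hold times X, and 75.0% has reacted, so the share comes to 22.5%. The neighbour flask gives 21.8%.

The earlier runs and the new flask stem from a simulated flask on assumed constants.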